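The numbers in the tables were generated by integration for an exercise, noise included.

**Bench note.** Z left blue, at 15 °C, faster than it left violet, at −5 °C: ρ was 2.48 min⁻¹ against 0.105 min⁻¹. Here ρ is my pseudo-first-order constant for Z + G → E, ln(Z charged / Z left)/t at the first reading, with Z left taken as what had not yet shown as E or X.

| flask | Z | G | temperature | remark | time |
|---|---|---|---|---|---|
| violet | 26 mM | 32 mM | −5 °C | run made earlier |  |
| blue | 26 mM | 130 mM | 15 °C | run made earlier |  |
| red | 52 mM | 65 mM | −5 °C | run made earlier |  |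
| west | 26 mM | 65.0 mM | 30 °C |  | 5.0 min |
| north-west | 26 mM | 65.0 mM | 0 °C |  | 5.0 min |

| run | time / min | E / % | X / % |
|---|---|---|---|
| violet | 1.33 | 12.2 | 0.8 |
| violet | 3.00 | 23.0 | 2.2 |
| violet | 8.00 | 41.4 | 3.9 |
| violet | 15.0 | 54.3 | 5.2 |
| blue | 0.500 | 59.1 | 11.9 |
| blue | 1.00 | 70.1 | 14.3 |
| blue | 3.00 | 69.6 | 11.6 |
| blue | 6.00 | 61.3 | 10.5 |
| red | 2.50 | 33.6 | 2.1 |
| red | 6.00 | 53.7 | 3.2 |
| red | 12.0 | 66.8 | 4.8 |
| red | 15.0 | 70.3 | 4.6 |

(standard deviation of a reading: 0.3 percentage points)

- percent here means Z units held: one D counts as two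
- what is said of E includes Q and D
- Q is a solid; its amount is given per volume of the solution
- steps under discussion: Z + E <-> D; G + X -> L; Z + G -> E; G -> J; G + E -> X; Q <-> E
- in an amount of E, one D counts as one E

- the flask with the highest share of E in all that became E or X or L ("all alike" if they lie within 1.5 percentage points) (west / north-west / all alike)
- share of E in all that became E or X or L, west
- share of E in all that became E or X or L, north-west

G takes Z to E in the step Z + G → E, and that is the step I counted. Per mM of G, ρ as read grew 5.82 times from violet to blue. I kept the same step in ln ρ per degree and took G at its charge, which gave h, the half-life of Z: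

west: h = 0.149 min, so 5.0 min holds 33.5 half-lives

north-west: h = 2.10 min, so 5.0 min holds 2.38 half-lives, Z left 19.2%

Leave north-west's timer alone: it gets fewer half-lives than west, and by my count Z is still there at its end.

The forecast put north-west highest, at 88% (83% to 92%), against 58% for west (35% to 74%), reading blue's fall of E as a “nearly zero-order drain from saturated solution”. My count spoke of Z, not of these shares.

West gave 82.7% and north-west 86.4%, so north-west stayed highest, with west 25 percentage points above the forecast. At 5.00 min west held G, its limiting reagent, at 0.35% of its charge. Z reached half conversion in 0.137 min against my 0.149 min, yet 33.5 half-lives of time ended with Z at 2.9%.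

    Z + E ⇌ D, settled at all times (K = 22.0 M⁻¹, ΔH = −17.0 kJ mol⁻¹)
    G + X → L (k = 2.77 M⁻¹ min⁻¹, Ea = 40.0 kJ mol⁻¹)
    Z + G → E (k = 5.99 M⁻¹ min⁻¹, Ea = 62.0 kJ mol⁻¹)
    G → J (k = 0.0291 min⁻¹, Ea = 77.0 kJ mol⁻¹)
    G + E → X (k = 8.56 M⁻¹ min⁻¹, Ea = 35.0 kJ mol⁻¹)
    Q ⇌ E, rate k6*(cs6 - [E]) while solid is left; crystals form when [E] > cs6 (solubility = 0.990 mM, k = 9.53 min⁻¹)
    (constants at 0 °C)

The neighbour is west with 39 mM of G: h becomes 0.249 min, or 20.1 half-lives in 5.0 min. Computed, it ended with Z at 19%, G at 0.057% of its charge, J at 15.8 mM, and E's share of all that became E or X or L at 90.7%.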